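The route rests on disconnecting the flavone C5–C4a bond, so that the A ring (C4a, C5–C8, C8a) is grown from dimethyl squarate onto a preformed 2-aryl-4-pyranone that already holds the B and C rings. The feature exploited is the oxygen on each of C5–C8: the adjacent 6,7-methoxyls are the squarate ester, 8-OMe is a methylated carbinol, and 5-OH, para to it and peri to C4=O, is a ketene oxygen. A single thermolysis of a racemic 2,3,4-trimethoxy-4-(4-oxopyran-2-yl)cyclobutenone opens the four-membered ring and closes the benzene ring (one C–C bond, one ring), delivering gardenin A directly with no protecting groups.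

Key step: step 3

Remark on the chemistry (assumption): gardenin A has no stereogenic element, so the single-enantiomer requirement is met by the achiral target itself. Precursor 9 is used as the racemate because its only stereocentre becomes aromatic C8 in step 3. All structures were checked atom by atom (9 and 12 are isomers, C21H22O9) and needed no correction. The C4 methyl ether of 9 is kept because it alone distinguishes 8-OMe from 5-OH.

Step 1
Reactants: 1 (E)-4-methoxybut-3-en-2-one; 2 3,4,5-trimethoxybenzoyl chloride
Product: 5 2-(3,4,5-trimethoxyphenyl)-4H-pyran-4-one, via lithium dienolate 3 (not isolated), via methoxyvinyl β-diketone 4 (not isolated)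
Conditions: LiHMDS (2.1 equiv), 1 (2.1 equiv), THF, −78 °C; then 2 (1.0 equiv), −78 °C; TFA quench, solvent switch; TFA, PhMe, rt
Reagents that add atoms: none
Why: The kinetic lithium dienolate of the methyl ketone is C-acylated by the aroyl chloride (crossed Claisen-type acylation, the surplus enolate taking up the acidic β-diketone proton), and under acid the enol oxygen of 4 adds 6-endo to the β-methoxy enone and expels methanol (oxa-Michael addition–elimination), the standard acid chloride to γ-pyranone annulation; no stereocentre is involved.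

Step 2
Reactants: 5 2-(3,4,5-trimethoxyphenyl)-4H-pyran-4-one; 6 dimethyl squarate (3,4-dimethoxycyclobut-3-ene-1,2-dione)
Product: 9 rac-2,3,4-trimethoxy-4-[4-oxo-6-(3,4,5-trimethoxyphenyl)-4H-pyran-2-yl]cyclobut-2-en-1-one, via 6-lithiopyranone 7 (not isolated), via lithium alkoxide adduct 8 (not isolated)
Conditions: LiTMP (from TMPH + n-BuLi, 1.05 equiv), THF, −78 °C, inverse addition of 5; cannulate into 6 (1.3 equiv), THF, −78 °C; MeOTf (1.2 equiv), −78 → 0 °C; aq. NaHCO3; product kept cold
Reagents that add atoms: methyl trifluoromethanesulfonate (MeOTf), COS(=O)(=O)C(F)(F)F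
Why: The vinylic C6–H next to the ring oxygen of the β-alkoxy enone is the most acidic proton of 5 and is removed by the non-nucleophilic amide as C2–H of chromones is (directed deprotonation); the alkenyllithium then adds 1,2 to one squarate carbonyl as sp2 organolithiums generally do, and the tertiary lithium alkoxide is methylated by methyl triflate (Williamson-type O-alkylation) much faster than the neutral pyranone carbonyl; the new quaternary centre forms as a racemate on purpose, since step 3 flattens it.

Step 3
Reactants: 9 rac-2,3,4-trimethoxy-4-[4-oxo-6-(3,4,5-trimethoxyphenyl)-4H-pyran-2-yl]cyclobut-2-en-1-one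
Product: 12 gardenin A (5-hydroxy-6,7,8-trimethoxy-2-(3,4,5-trimethoxyphenyl)-4H-chromen-4-one), via dienylketene 10 (not isolated), via 4aH-chromene-4,5-dione 11 (not isolated)
Conditions: PhMe (dry, degassed, ca. 0.02 M), 110 °C, Ar (p-xylene, 140 °C if slow); crystallisation
Reagents that add atoms: none
Why: Proposed new method: heating should trigger thermal conrotatory 4π opening of the cyclobutenone C1–C4 bond to the (Z)-dienylketene 10, whose electrophilic ketene carbon and the nucleophilic enone α-carbon (C3) of the pyranone C2=C3 bond then join in a thermal disrotatory 6π electrocyclisation (the one ring closed, the six-membered carbocyclic A ring, through the C5–C4a bond) to dienone 11, which enolises to the aromatic, hydrogen-bonded 5-hydroxyflavone in an overall isomerisation with no by-product. The closest known reaction type is the Moore ring expansion of 4-aryl- and 4-alkenyl-4-alkoxycyclobutenones derived from squarates to annulated hydroquinone monoethers; a 4-oxopyran-2-yl group has not served as the 2π partner, but its C2=C3 bond is an enol-ether-like alkene in a weakly aromatic ring and should behave like the known alkenyl and furyl cases. No stereocentre is created: C4 of 9 becomes aromatic C8 and the transient C4a–H centre of 11 is lost on tautomerisation. The selectivity needed is torquoselectivity, secured by the C4 methoxy donor, which rotates outward and so turns the pyranonyl group inward beside the ketene; because the opening is reversible, any ketene with the pyranonyl outward should reclose and be recycled. Regiochemistry is fixed because, from pyranone C2, only C3 offers a π bond within reach (the other neighbour is the ring oxygen), so the squarate methoxyls land on C6 and C7, the carbinol ether on C8, the ketene oxygen as 5-OH and the pyranone oxygen as O1.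

Compound list
1 | (E)-4-methoxybut-3-en-2-one | CO/C=C/C(C)=O | starting material
2 | 3,4,5-trimethoxybenzoyl chloride | COc1cc(C(Cl)=O)cc(OC)c1OC | starting material
3 | lithium (E)-4-methoxybuta-1,3-dien-2-olate (lithium dienolate of 1) | CO/C=C/C(=C)O[Li] | intermediate
4 | (E)-5-methoxy-1-(3,4,5-trimethoxyphenyl)pent-4-ene-1,3-dione | CO/C=C/C(=O)CC(=O)c1cc(OC)c(OC)c(OC)c1 | intermediate
5 | 2-(3,4,5-trimethoxyphenyl)-4H-pyran-4-one | COc1cc(-c2cc(=O)cco2)cc(OC)c1OC | intermediate
6 | dimethyl squarate (3,4-dimethoxycyclobut-3-ene-1,2-dione) | COC1=C(OC)C(=O)C1=O | starting material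
7 | 6-lithio-2-(3,4,5-trimethoxyphenyl)-4H-pyran-4-one | COc1cc(-c2cc(=O)cc([Li])o2)cc(OC)c1OC | intermediate
8 | lithium rac-2,3-dimethoxy-4-oxo-1-[4-oxo-6-(3,4,5-trimethoxyphenyl)-4H-pyran-2-yl]cyclobut-2-en-1-olate | COC1=C(OC)C(O[Li])(C1=O)c1cc(=O)cc(o1)-c1cc(OC)c(OC)c(OC)c1 | intermediate
9 | rac-2,3,4-trimethoxy-4-[4-oxo-6-(3,4,5-trimethoxyphenyl)-4H-pyran-2-yl]cyclobut-2-en-1-one | COC1=C(OC)C(OC)(C1=O)c1cc(=O)cc(o1)-c1cc(OC)c(OC)c(OC)c1 | intermediate
10 | (Z)-2,3,4-trimethoxy-4-[4-oxo-6-(3,4,5-trimethoxyphenyl)-4H-pyran-2-yl]buta-1,3-dien-1-one (ketenyl and pyranonyl cis) | O=C=C(OC)/C(OC)=C(/OC)c1cc(=O)cc(o1)-c1cc(OC)c(OC)c(OC)c1 | intermediate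
11 | rac-6,7,8-trimethoxy-2-(3,4,5-trimethoxyphenyl)-4aH-chromene-4,5-dione | COC1=C(OC)C(=O)C2C(=O)C=C(c3cc(OC)c(OC)c(OC)c3)OC2=C1OC | intermediate
12 | gardenin A, 5-hydroxy-6,7,8-trimethoxy-2-(3,4,5-trimethoxyphenyl)-4H-chromen-4-one (achiral) | COc1cc(-c2cc(=O)c3c(O)c(OC)c(OC)c(OC)c3o2)cc(OC)c1OC | target

Total step count: 3. Longest linear sequence: 3 steps (1 and 2 to 5, then 9, then 12).

Steps most likely to fail

1. Step 3 (Proposed new method). After ring opening, the ketene may be consumed by intermolecular reactions, or closure onto the pyranone π bond may be slower than decomposition at the temperature the opening needs. The fallback uses known chemistry, sets out from 2 and returns to the route at 12. Acid chloride 2 is esterified (pyridine, DMAP, CH2Cl2) with purchased 2'-hydroxy-3',4',5',6'-tetramethoxyacetophenone (CC(=O)c1c(O)c(OC)c(OC)c(OC)c1OC, assumed to be a catalogue compound) to give 2-acetyl-3,4,5,6-tetramethoxyphenyl 3,4,5-trimethoxybenzoate F1. Baker–Venkataraman acyl migration (KOH, pyridine, 50 °C) should give 1-(2-hydroxy-3,4,5,6-tetramethoxyphenyl)-3-(3,4,5-trimethoxyphenyl)propane-1,3-dione F2. Acid cyclodehydration (cat. H2SO4, AcOH, 100 °C) should give 5,6,7,8-tetramethoxy-2-(3,4,5-trimethoxyphenyl)-4H-chromen-4-one F3. Chelation-directed cleavage of only the peri 5-methyl ether (BCl3, CH2Cl2, −78 → 0 °C) then gives 12.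

2. Step 2. The lithiated pyranone may self-condense or fragment before it meets the squarate, and the triflate may alkylate the pyranone carbonyl in competition with the alkoxide. The fallback sets out from 5 and returns at 9. C6 is magnesiated with TMPMgCl·LiCl (THF, −40 °C) to the less basic 6-(chloromagnesio)-2-(3,4,5-trimethoxyphenyl)-4H-pyran-4-one F4. This is added to 6 (−40 → 0 °C, aq. NH4Cl work-up) to give the isolable tertiary alcohol rac-4-hydroxy-2,3-dimethoxy-4-[4-oxo-6-(3,4,5-trimethoxyphenyl)-4H-pyran-2-yl]cyclobut-2-en-1-one F5. A separate neutral etherification (MeI, Ag2O, MeCN, rt, dark) then gives 9.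

3. Step 1. O-acylation or double acylation of the dienolate and base-induced oligomerisation of the sensitive methoxyenone may erode the annulation. The fallback sets out from 2 and returns at 5. Compound 2 acylates the lithium enolate of acetone (LiHMDS, THF, −78 °C, 2 equiv of enolate) to give 1-(3,4,5-trimethoxyphenyl)butane-1,3-dione F6. Its dianion (LDA, 2.2 equiv, THF, 0 °C) is formylated at the terminal methyl with ethyl formate to give 3,5-dioxo-5-(3,4,5-trimethoxyphenyl)pentanal F7 (enol form). Acid (cat. H2SO4, AcOH, or TFA) cyclodehydrates this triketone equivalent to 5.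

Further compounds
F1 | step 3 | 2-acetyl-3,4,5,6-tetramethoxyphenyl 3,4,5-trimethoxybenzoate | CC(=O)c1c(OC(=O)c2cc(OC)c(OC)c(OC)c2)c(OC)c(OC)c(OC)c1OC
F2 | step 3 | 1-(2-hydroxy-3,4,5,6-tetramethoxyphenyl)-3-(3,4,5-trimethoxyphenyl)propane-1,3-dione | COc1cc(C(=O)CC(=O)c2c(O)c(OC)c(OC)c(OC)c2OC)cc(OC)c1OC
F3 | step 3 | 5,6,7,8-tetramethoxy-2-(3,4,5-trimethoxyphenyl)-4H-chromen-4-one | COc1cc(-c2cc(=O)c3c(OC)c(OC)c(OC)c(OC)c3o2)cc(OC)c1OC
F4 | step 2 | 6-(chloromagnesio)-2-(3,4,5-trimethoxyphenyl)-4H-pyran-4-one | COc1cc(-c2cc(=O)cc([Mg]Cl)o2)cc(OC)c1OC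
F5 | step 2 | rac-4-hydroxy-2,3-dimethoxy-4-[4-oxo-6-(3,4,5-trimethoxyphenyl)-4H-pyran-2-yl]cyclobut-2-en-1-one | COC1=C(OC)C(O)(C1=O)c1cc(=O)cc(o1)-c1cc(OC)c(OC)c(OC)c1
F6 | step 1 | 1-(3,4,5-trimethoxyphenyl)butane-1,3-dione | CC(=O)CC(=O)c1cc(OC)c(OC)c(OC)c1
F7 | step 1 | 3,5-dioxo-5-(3,4,5-trimethoxyphenyl)pentanal | O=CCC(=O)CC(=O)c1cc(OC)c(OC)c(OC)c1
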